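At early times the ochre run has used starting material faster than the blue run, 14.1 mM against 8.30 mM at 5.8 min, and their recipes differ in one line.

| setting | blue | grey | ochre | red | violet |
|---|---|---|---|---|---|
| starting material | 100 mM | 40.0 mM | 100 mM | 100 mM | 100 mM |
| reagent | 120 mM | 60.0 mM | 120 mM | 240 mM | 120 mM |
| free catalyst | 1.00 mM | 1.00 mM | 2.00 mM | 1.00 mM | 1.00 mM |
| time |  |  |  |  | 80 min |

The blue and ochre runs share their charges of starting material and reagent, but the ochre run has 2.00 mM of free catalyst against 1.00 mM. So I lay their readings side by side.

| run | time / min | [starting material] / mM |
|---|---|---|
| blue run | 1.6 | 97.6 |
| blue run | 3.0 | 95.7 |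
| blue run | 5.8 | 91.7 |
| blue run | 11 | 84.3 |
| blue run | 21 | 74.5 |
| blue run | 40 | 54.6 |
| grey run | 1.6 | 38.2 |
| grey run | 3.0 | 37.8 |
| grey run | 5.8 | 36.0 |
| grey run | 11 | 31.0 |
| grey run | 21 | 24.1 |
| grey run | 40 | 10.9 |
| ochre run | 1.6 | 95.0 |
| ochre run | 3.0 | 92.2 |
| ochre run | 5.8 | 85.9 |
| ochre run | 11 | 74.4 |
| ochre run | 21 | 50.6 |
| ochre run | 40 | 20.6 |
| red run | 1.6 | 96.8 |
| red run | 3.0 | 94.6 |
| red run | 5.8 | 85.7 |
| red run | 11 | 74.7 |
| red run | 21 | 53.9 |
| red run | 40 | 18.9 |

(standard deviation of a reading: 1 mM)

The ochre run reads 74.4 mM at 11 min and the blue run reads 74.5 mM at 21 min. The products of c(free catalyst) and time are 1.32 M·s and 1.26 M·s, so at this pair of readings the two runs lie close together on that axis. The red and grey runs have other charges, so I keep them off this axis.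

- Overall: starting material + reagent -> product, with free catalyst as catalyst.
- Constant volume, constant temperature.
- Bound and free are read together.
- An order is taken over about fifteen percent of the charge, up and down.

Bound and free are read together, so each reading also counts starting material held on the catalyst.

* reaction order in [reagent] at the outset, round the charge of the blue run, defined at two percent of the starting material turned into product
* reaction order in [starting material] at the outset, round the charge of the blue run, defined at two percent of the starting material turned into product (one fixed amount of product, the same in the runs compared)
* the grey run starts with 60.0 mM less of starting material and of reagent than the blue run, and with no product. Compared where both hold the same amount of starting material, once fifteen percent of what the grey run was charged with has turned into product, is the grey run faster, slower or alike (within a tenth)?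
* starting material in the violet run at 80 min, as a share of the starting material charged

The violet run has the blue recipe, so it can go on the axis. At 80 min it has 4.80 M·s of catalyst-time, charged free catalyst times elapsed time. The ochre run reaches 4.80 M·s at 40 min and reads 20.6 mM there, so my reckoning for the violet run is 20.6%, give or take 1.00%.

The forecast says “The runs overlay on a time × catalyst axis”. It gives 0.8 in reagent, 0 in starting material, alike for the comparison and 22% for the violet run, 1.4 percentage points above my value.

The flask gives orders of 0.91 in reagent and −0.42 in starting material, alike for the comparison and 20.8% for the violet run. The forecast and the flask part on the order in starting material, 0 against −0.42.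

    free catalyst + starting material → catalyst-substrate complex (126.6 /M/min)
    catalyst-substrate complex + reagent → product + free catalyst (27.36 /M/min)
    catalyst-substrate complex + starting material ⇌ doubly bound catalyst, settled at all times (13.50 /M)

At 4.80 M·s of catalyst-time the violet run holds 20.8% of its charge, and the blue and ochre runs bring product to half of their charge at 2.66 M·s and 2.65 M·s. From the outset of the blue run, free catalyst takes up starting material and the complex passes on to product with the reagent, while the doubly bound catalyst stands at about 1.35 times the complex. By 80 min in the violet run, with about 40.8 mM of reagent present, that ratio has dropped to about 0.281.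

The earlier runs and the new flask are simulated for an exercise; noise was put on by code.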